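Compound numbers follow the order of the steps below: 1–4 are the oxirane branch, 5–8 the phenacyl bromide branch, 9–24 the main line, and 24 is the target.

## The problem

Target 24 is an isoflavone whose ring A carries a substituent on every carbon: a methoxy group at C5, a (2S)-2-hydroxy-3-methylbutyl chain at C6, a free hydroxyl at C7, a prenyl group at C8, and the fusion carbons C4a and C8a. The pyranone ring C carries the 4-hydroxyphenyl ring B at C3. The first task is regiochemical: three different carbon substituents (at C6, C8 and C4a) must be placed between three oxygens, of which one stays a methyl ether, one ends as a free phenol and one becomes O1. The only stereocentre is the carbinol carbon of the C6 side chain. It is isolated from all other functionality, so it can neither be set by nor control anything else, and is best taken from the chiral pool and never broken at its C–O bond afterwards. The prenyl group ortho to the C7 hydroxyl is the fragile element: strong protic or Lewis acid closes it onto O7 as a chroman, and it rules out hydrogenolysis and electrophilic oxidants. The 4-pyranone opens under strong aqueous base, and the C5 methyl ether has to stay distinct from the two phenols throughout. The feature that allows the key step is the C3–C4 bond of ring C. Once C2=C3 is written as its hydrate, C4 (on C4a of ring A) is the carbon of a benzaldehyde and C3 is the carbon of an aryl ketone, linked through C4a, C8a, O1 and C2. Both are electrophilic, so the bond can be made only if one of them is inverted in polarity.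

## Retrosynthesis

**24 to 23.** Only protecting groups are removed: the methoxymethyl (MOM) ethers at O7 and O4′ and the tert-butyldimethylsilyl ether of the side-chain carbinol. A silyl ether is chosen for the alcohol rather than a third acetal because an alkyl MOM ether needs stronger acid than the prenyl/phenol pair should see. The forward step asks for one mild acid treatment that leaves the alkene and the methyl ether alone.

**23 to 21.** Water is added across C2=C3 to give tertiary α-ketol 21. This removes the enol-ether double bond from the list of things to be built and reveals C3 as a carbinol. The forward elimination has no regiochemical choice because only C2 carries hydrogens next to C3, and it erases whatever configuration C3 has.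

**21 to 20 (key cut, C3–C4).** The neighbouring cuts are C4–C4a (an acylation of ring A in acid) and O1–C8a (an aryne or substitution at a hindered carbon). Cutting C3–C4 instead turns the bicyclic core into acyclic keto aldehyde 20, whose two carbonyl groups are each accessible by robust chemistry and whose closure runs under weak base. The forward reaction must turn the C4 aldehyde into an acyl anion equivalent and add it to the ketone in preference to aldol chemistry.

**20 to 19 and 8 (O1–C2).** The aryl ether is cut at the CH2–O bond into salicylaldehyde 19 and phenacyl bromide 8. Bromide 8 comes from 4′-hydroxyacetophenone (5) through MOM ether 6 and its silyl enol ether 7. The forward step is a phenoxide alkylation kept cold enough to avoid aldol cyclodehydration.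

**19 to 18 to 16 (O8a–acetal, then C4a–CHO).** The aldehyde serves twice. It is the benzoin partner, and in 18 it is the one group that distinguishes the MOM ether at C8a (ortho to C=O, chelating) from the MOM ether at C7. Aldehyde 18 is cut at C4a–CHO to arene 16, which has a single ring hydrogen; forward, this is metalation to aryllithium 17 and formylation.

**16 to 15 to 13 and 4 (C6–CH2).** Removing the silyl group gives alcohol 15. Cutting the bond between C6 and the side-chain CH2 gives aryllithium 14 (from arene 13) and (R)-2-isopropyloxirane 4, which brings the stereocentre ready-made. Oxirane 4 comes from L-valine (1) through chloro acid 2 and chlorohydrin 3: retention in the chlorination, then one inversion in the ring closure. Opening at the CH2 carbon leaves the stereocentre untouched, and the (R)-oxirane maps onto the (S)-carbinol.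

**13 to 10 and 11 to 9 (C8–prenyl).** The prenyl group is cut off to give aryllithium 12, prenyl bromide (11) and the symmetric bis-MOM ether 10 of 5-methoxyresorcinol (9). Putting the C8 substituent in first has a specific advantage: the hydrogen between the two acetals is the best metalation site in 10, and once it is substituted the two remaining hydrogens of 13 are equivalent, so the second metalation needs no regiocontrol.

## Roads not taken

**Alternative 1: Danheiser benzannulation of ring A.** The cut dismantles ring A itself. Heating cyclobutenone A2 (3-methoxy, with the silyl-protected side chain at C2) with prenyl-substituted siloxyalkyne A3 would form C8a–C8, C7–C6 and C8a–C4a and give phenol A1. The sequence is 4π-opening to a vinylketene, [2+2] addition to the ynol ether, a second 4π-opening and a 6π-closure.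
- Merits: the order of five substituents is fixed by the mechanism and no metalation regiochemistry arises. The C8a oxygen emerges as a free phenol and the C7 oxygen as a silyl ether, so the two are differentiated from the start. In this respect it is better than the chosen plan, which needs the chelation-controlled step 11.
- Weak points: A2 and A3 are each multistep compounds. A2 needs the stereocentre and a regiodefined 2-alkyl-3-alkoxycyclobutenone; A3 is hydrolytically labile. A 3-alkoxycyclobutenone opens only at high temperature. A1 still lacks the C4a carbon, so formylation, etherification and all of ring C remain.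
- Comparison: the benzannulation would replace only steps 6–10 (five steps from a bought arene) with a longer convergent preparation. The chosen plan is shorter; what it sets against the regiochemical certainty of A1 is the symmetry of 10 and 13 and the established directing order of acetal over methyl ether.

**Alternative 2: aryne insertion at O1–C8a and C4–C4a.** Fluoride (CsF) would release the C4a–C8a aryne from ortho-silylaryl triflate A5. The carboxylate of arylacetic acid A6 adds at C8a, the C4a aryl anion takes the acyl group, and 2′-hydroxydeoxybenzoin A4 results; a one-carbon insertion then closes ring C.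
- Merits: it is convergent. The C5 methoxy group steers the nucleophile to the remote aryne carbon C8a and places the anion next to itself at C4a. The closure of A4 to the isoflavone with a formamide acetal is the most reliable isoflavone synthesis known and needs no dehydration; in this respect it is better than the chosen plan.
- Weak points: A5 is hexasubstituted and needs all the ring A work of the chosen route plus ortho-silylation and triflation. The native C8a oxygen is discarded as triflate and put back. Addition at C8a occurs next to the prenyl group, and protonation of the aryl anion before acyl transfer gives only the aryl ester.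
- Comparison: the chosen plan keeps the native oxygen and makes C4–C4a by a simple formylation. It has to set the less tested benzoin on a hindered aldehyde against this, and it keeps the deoxybenzoin closure in reserve as the fallback for step 13.

**Alternative 3: Friedel–Crafts closure at C4–C4a.** (Z)-3-Aryloxy-2-arylacrylic acid A8 would be activated as its mixed anhydride with trifluoroacetic anhydride, and C4a would attack the acyl carbon to give tris-MOM isoflavone A7 directly.
- Merits: C4a is the most nucleophilic ring position (ortho to the methoxy group and to O1, para to O7). Ring A needs no aldehyde, which saves the third metalation. The product is already at the isoflavone oxidation level, so the route after ring A is one to two steps shorter than the chosen one. This is a real advantage.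
- Weak points: the trifluoroacetic medium threatens exactly the delicate groups, namely the MOM acetals, the electron-rich aryl vinyl ether (hydrolysis) and the prenyl group (protonation, then closure onto O7 or addition of trifluoroacetate). A8 also requires the C8a phenol to be distinguished from the C7 oxygen without the aldehyde that makes this easy in the chosen route.
- Comparison: the chosen plan has more steps, but every step from ring A assembly to the last deprotection runs under basic or neutral, non-electrophilic conditions.

Key step: step 13

Remark on the chemistry: ketol 21 is expected as a mixture of both C3 epimers and is drawn without a descriptor at C3; the epimers need not be separated because step 14 makes C3 trigonal.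

## Route

Step 1
Reactants: 1 L-valine
Product: 2 (2S)-2-chloro-3-methylbutanoic acid
Conditions: NaNO2, 5 M aq. HCl, 0 °C → rt
Reagents that add atoms: hydrogen chloride, Cl
Why: Chlorodeamination by diazotisation; substitution of the diazonium group with participation of the neighbouring carboxylate proceeds by double inversion, so the (S) configuration is retained.

Step 2
Reactants: 2 (2S)-2-chloro-3-methylbutanoic acid
Product: 3 (2S)-2-chloro-3-methylbutan-1-ol
Conditions: LiAlH4, Et2O, 0 °C, short reaction time
Reagents that add atoms: none
Why: Hydride reduction of the carboxylic acid to the primary alcohol is faster at 0 °C than attack on the secondary C–Cl bond; the stereocentre is not involved.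

Step 3
Reactants: 3 (2S)-2-chloro-3-methylbutan-1-ol
Product: 4 (2R)-2-(propan-2-yl)oxirane
Conditions: KOH (50% aq.), 0 → 40 °C, product distilled out
Reagents that add atoms: none
Why: Intramolecular Williamson etherification; the alkoxide displaces chloride from the rear, one inversion at C2 turns the (S)-chlorohydrin into the (R)-oxirane.

Step 4
Reactants: 5 4′-hydroxyacetophenone
Product: 6 1-[4-(methoxymethoxy)phenyl]ethan-1-one
Conditions: MOMCl, i-Pr2NEt, CH2Cl2, 0 °C → rt
Reagents that add atoms: chloromethyl methyl ether (MOMCl), COCCl
Why: O-Alkylation of the phenol with an α-chloro ether (MOM protection); the acetal masks the ring B phenol against the bases used later.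

Step 5
Reactants: 6 1-[4-(methoxymethoxy)phenyl]ethan-1-one
Product: 8 2-bromo-1-[4-(methoxymethoxy)phenyl]ethan-1-one, via trimethylsilyl enol ether 7 (not isolated)
Conditions: LiN(SiMe3)2, Me3SiCl, THF, −78 °C; then NBS, −78 → 0 °C
Reagents that add atoms: N-bromosuccinimide, O=C1CCC(=O)N1Br
Why: Enolate silylation followed by electrophilic bromination of the silyl enol ether gives the monobromo ketone without free HBr, which would cleave the acetal; there is only one enolisable position.

Step 6
Reactants: 9 5-methoxyresorcinol
Product: 10 1-methoxy-3,5-bis(methoxymethoxy)benzene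
Conditions: MOMCl, i-Pr2NEt, CH2Cl2, 0 °C → rt
Reagents that add atoms: chloromethyl methyl ether (MOMCl), COCCl
Why: Twofold MOM protection; the acetals are the strongest directing groups for the metalations that follow and are later removable by mild acid.

Step 7
Reactants: 10 1-methoxy-3,5-bis(methoxymethoxy)benzene; 11 prenyl bromide (1-bromo-3-methylbut-2-ene)
Product: 13 5-methoxy-1,3-bis(methoxymethoxy)-2-(3-methylbut-2-en-1-yl)benzene, via aryllithium 12 (not isolated)
Conditions: n-BuLi, THF, 0 °C; then CuBr·SMe2 (10 mol %), 11, −78 °C → rt
Reagents that add atoms: none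
Why: Directed ortho-metalation: the hydrogen between the two chelating MOM ethers is removed in preference to those next to the weaker methoxy director; copper-catalysed coupling with the primary allylic bromide at its unsubstituted end gives the prenyl arene.

Step 8
Reactants: 13 5-methoxy-1,3-bis(methoxymethoxy)-2-(3-methylbut-2-en-1-yl)benzene; 4 (2R)-2-(propan-2-yl)oxirane
Product: 15 (2S)-1-[6-methoxy-2,4-bis(methoxymethoxy)-3-(3-methylbut-2-en-1-yl)phenyl]-3-methylbutan-2-ol, via aryllithium 14 (not isolated)
Conditions: n-BuLi, THF, 0 °C; then 4, BF3·OEt2, −78 °C; aq. NaHCO3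
Reagents that add atoms: none
Why: The two remaining ring hydrogens of 13 are equivalent and each lies between a MOM ether and the methoxy group, so this second directed ortho-metalation needs no regiocontrol; BF3·OEt2 promotes opening of the monosubstituted oxirane at its CH2 carbon by the aryllithium, the stereocentre is untouched and the (R)-oxirane gives the (S)-carbinol (the descriptor changes only through the priority rules).

Step 9
Reactants: 15 (2S)-1-[6-methoxy-2,4-bis(methoxymethoxy)-3-(3-methylbut-2-en-1-yl)phenyl]-3-methylbutan-2-ol
Product: 16 tert-butyl{[(2S)-1-[6-methoxy-2,4-bis(methoxymethoxy)-3-(3-methylbut-2-en-1-yl)phenyl]-3-methylbutan-2-yl]oxy}dimethylsilane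
Conditions: TBSCl, imidazole, DMF, 40 °C
Reagents that add atoms: tert-butyldimethylsilyl chloride (TBSCl), CC(C)(C)[Si](C)(C)Cl
Why: Silylation of the secondary alcohol with the chloride and imidazole avoids silyl triflates, which could attack the aryl acetals; the silyl ether withstands n-BuLi, MgBr2, carbonate, amines and SOCl2/pyridine.

Step 10
Reactants: 16 tert-butyl{[(2S)-1-[6-methoxy-2,4-bis(methoxymethoxy)-3-(3-methylbut-2-en-1-yl)phenyl]-3-methylbutan-2-yl]oxy}dimethylsilane
Product: 18 3-[(2S)-2-{[tert-butyl(dimethyl)silyl]oxy}-3-methylbutyl]-2-methoxy-4,6-bis(methoxymethoxy)-5-(3-methylbut-2-en-1-yl)benzaldehyde, via aryllithium 17 (not isolated)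
Conditions: n-BuLi, TMEDA, THF, −20 → 0 °C; then DMF, 0 °C → rt; H2O
Reagents that add atoms: N,N-dimethylformamide (DMF), CN(C)C=O
Why: Third directed ortho-metalation at the only remaining ring hydrogen, flanked by a MOM ether and the methoxy group, then formylation of the aryllithium with DMF (Bouveault aldehyde synthesis); kinetic ring metalation is expected to outrun deprotonation of the benzylic–allylic CH2 of the prenyl group.

Step 11
Reactants: 18 3-[(2S)-2-{[tert-butyl(dimethyl)silyl]oxy}-3-methylbutyl]-2-methoxy-4,6-bis(methoxymethoxy)-5-(3-methylbut-2-en-1-yl)benzaldehyde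
Product: 19 3-[(2S)-2-{[tert-butyl(dimethyl)silyl]oxy}-3-methylbutyl]-6-hydroxy-2-methoxy-4-(methoxymethoxy)-5-(3-methylbut-2-en-1-yl)benzaldehyde
Conditions: MgBr2·OEt2, Et2O–CH2Cl2, 0 °C → rt
Reagents that add atoms: none
Why: Chelation-controlled acetal cleavage: MgBr2 binds between the aldehyde oxygen and the ortho MOM oxygen and bromide opens only that activated acetal, as in the selective cleavage of ethers ortho to aryl carbonyl groups; the other MOM ether has no carbonyl neighbour, the chelated methyl ether is not an acetal and reacts far more slowly, and the silyl ether is inert to MgBr2.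

Step 12
Reactants: 19 3-[(2S)-2-{[tert-butyl(dimethyl)silyl]oxy}-3-methylbutyl]-6-hydroxy-2-methoxy-4-(methoxymethoxy)-5-(3-methylbut-2-en-1-yl)benzaldehyde; 8 2-bromo-1-[4-(methoxymethoxy)phenyl]ethan-1-one
Product: 20 3-[(2S)-2-{[tert-butyl(dimethyl)silyl]oxy}-3-methylbutyl]-2-methoxy-4-(methoxymethoxy)-6-{2-[4-(methoxymethoxy)phenyl]-2-oxoethoxy}-5-(3-methylbut-2-en-1-yl)benzaldehyde
Conditions: K2CO3, acetone, rt
Reagents that add atoms: none
Why: Williamson etherification of the acidic phenol with a phenacyl bromide, one of the fastest SN2 electrophiles; room temperature and carbonate base keep the product from aldol cyclodehydration to a benzofuran (Rap–Stoermer reaction).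

Step 13
Reactants: 20 3-[(2S)-2-{[tert-butyl(dimethyl)silyl]oxy}-3-methylbutyl]-2-methoxy-4-(methoxymethoxy)-6-{2-[4-(methoxymethoxy)phenyl]-2-oxoethoxy}-5-(3-methylbut-2-en-1-yl)benzaldehyde
Product: 21 6-[(2S)-2-{[tert-butyl(dimethyl)silyl]oxy}-3-methylbutyl]-3-hydroxy-5-methoxy-7-(methoxymethoxy)-3-[4-(methoxymethoxy)phenyl]-8-(3-methylbut-2-en-1-yl)-2,3-dihydro-4H-chromen-4-one (both C3 epimers)
Conditions: 2-(pentafluorophenyl)-6,7-dihydro-5H-pyrrolo[2,1-c][1,2,4]triazol-2-ium tetrafluoroborate (20 mol %), Et3N (20 mol %), THF, 25–40 °C
Reagents that add atoms: none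
Why: Et3N deprotonates the triazolium salt, the free carbene adds to the C4 aldehyde of 20, and proton transfer gives the Breslow intermediate, in which the former aldehyde carbon is nucleophilic. This carbon attacks the carbonyl carbon of the tethered aryl ketone and forms C3–C4; proton transfer and loss of the carbene give ketol 21 and return the catalyst. The closest known reaction type is the carbene-catalysed intramolecular crossed aldehyde–ketone benzoin reaction of 2-(2-aryl-2-oxoethoxy)benzaldehydes, which gives 3-aryl-3-hydroxychroman-4-ones. Ring C closes in the 6-exo-trig mode, the ketone C=O lying outside the new ring C4–C4a–C8a–O1–C2–C3. The new stereocentre C3 is not controlled, because the catalyst is achiral and the side-chain stereocentre is too remote; both epimers are expected and both give the same alkene in step 14. The selectivity needed is chemoselectivity: crossed benzoin against base-induced aldol closure of the aryloxymethyl ketone onto the aldehyde (five-membered ring, then benzofuran) and against intermolecular aldehyde dimerisation. It is secured by a weak amine base in catalytic amount paired with an acidic N-pentafluorophenyl triazolium salt, by the six-membered tether, and by the two ortho substituents of the aldehyde, which slow bimolecular reactions; the ketone cannot itself become an acyl anion, so only the crossed product can form. The small, electron-poor N-aryl group is chosen because the aldehyde is flanked by two ortho oxygens.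

Step 14
Reactants: 21 6-[(2S)-2-{[tert-butyl(dimethyl)silyl]oxy}-3-methylbutyl]-3-hydroxy-5-methoxy-7-(methoxymethoxy)-3-[4-(methoxymethoxy)phenyl]-8-(3-methylbut-2-en-1-yl)-2,3-dihydro-4H-chromen-4-one
Product: 23 6-[(2S)-2-{[tert-butyl(dimethyl)silyl]oxy}-3-methylbutyl]-5-methoxy-7-(methoxymethoxy)-3-[4-(methoxymethoxy)phenyl]-8-(3-methylbut-2-en-1-yl)-4H-chromen-4-one, via chlorosulfite ester 22 (not isolated)
Conditions: SOCl2, pyridine, CH2Cl2, 0 °C → rt
Reagents that add atoms: none
Why: Dehydration of a tertiary alcohol with SOCl2/pyridine: the chlorosulfite is formed and pyridine removes a C2 hydrogen in a β-elimination; C2 carries the only hydrogens next to C3, so the alkene can form only across C2–C3, and conjugation with the C4 carbonyl and O1 drives it, both C3 epimers converging.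

Step 15
Reactants: 23 6-[(2S)-2-{[tert-butyl(dimethyl)silyl]oxy}-3-methylbutyl]-5-methoxy-7-(methoxymethoxy)-3-[4-(methoxymethoxy)phenyl]-8-(3-methylbut-2-en-1-yl)-4H-chromen-4-one
Product: 24 7-hydroxy-6-[(2S)-2-hydroxy-3-methylbutyl]-3-(4-hydroxyphenyl)-5-methoxy-8-(3-methylbut-2-en-1-yl)-4H-chromen-4-one (CNP0323282.1)
Conditions: 3 M aq. HCl, MeOH, 45 °C
Reagents that add atoms: none
Why: Acid hydrolysis of the two aryl MOM acetals and solvolysis of the secondary silyl ether should proceed under dilute HCl in methanol below the conditions that hydrate or cyclise a prenyl group; only O–CH2 and O–Si bonds break, so the (S) configuration is retained.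

## Compound list

1 | L-valine | CC(C)[C@H](N)C(=O)O | starting material
2 | (2S)-2-chloro-3-methylbutanoic acid | CC(C)[C@H](Cl)C(=O)O | intermediate
3 | (2S)-2-chloro-3-methylbutan-1-ol | CC(C)[C@H](Cl)CO | intermediate
4 | (2R)-2-(propan-2-yl)oxirane | CC(C)[C@@H]1CO1 | intermediate
5 | 4′-hydroxyacetophenone | CC(=O)c1ccc(O)cc1 | starting material
6 | 1-[4-(methoxymethoxy)phenyl]ethan-1-one | CC(=O)c1ccc(OCOC)cc1 | intermediate
7 | {1-[4-(methoxymethoxy)phenyl]ethenyloxy}trimethylsilane (not isolated) | C=C(O[Si](C)(C)C)c1ccc(OCOC)cc1 | intermediate
8 | 2-bromo-1-[4-(methoxymethoxy)phenyl]ethan-1-one | BrCC(=O)c1ccc(OCOC)cc1 | intermediate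
9 | 5-methoxyresorcinol | COc1cc(O)cc(O)c1 | starting material
10 | 1-methoxy-3,5-bis(methoxymethoxy)benzene | COc1cc(OCOC)cc(OCOC)c1 | intermediate
11 | prenyl bromide (1-bromo-3-methylbut-2-ene) | CC(C)=CCBr | starting material
12 | [4-methoxy-2,6-bis(methoxymethoxy)phenyl]lithium (not isolated) | [Li]c1c(OCOC)cc(OC)cc1OCOC | intermediate
13 | 5-methoxy-1,3-bis(methoxymethoxy)-2-(3-methylbut-2-en-1-yl)benzene | COc1cc(OCOC)c(CC=C(C)C)c(OCOC)c1 | intermediate
14 | [6-methoxy-2,4-bis(methoxymethoxy)-3-(3-methylbut-2-en-1-yl)phenyl]lithium (not isolated) | [Li]c1c(OC)cc(OCOC)c(CC=C(C)C)c1OCOC | intermediate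
15 | (2S)-1-[6-methoxy-2,4-bis(methoxymethoxy)-3-(3-methylbut-2-en-1-yl)phenyl]-3-methylbutan-2-ol | COc1cc(OCOC)c(CC=C(C)C)c(OCOC)c1C[C@H](O)C(C)C | intermediate
16 | tert-butyl{[(2S)-1-[6-methoxy-2,4-bis(methoxymethoxy)-3-(3-methylbut-2-en-1-yl)phenyl]-3-methylbutan-2-yl]oxy}dimethylsilane | COc1cc(OCOC)c(CC=C(C)C)c(OCOC)c1C[C@H](O[Si](C)(C)C(C)(C)C)C(C)C | intermediate
17 | aryllithium of 16 at the last ring position, between the methoxy group and a MOM ether (not isolated) | [Li]c1c(OC)c(C[C@H](O[Si](C)(C)C(C)(C)C)C(C)C)c(OCOC)c(CC=C(C)C)c1OCOC | intermediate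
18 | 3-[(2S)-2-{[tert-butyl(dimethyl)silyl]oxy}-3-methylbutyl]-2-methoxy-4,6-bis(methoxymethoxy)-5-(3-methylbut-2-en-1-yl)benzaldehyde | COc1c(C=O)c(OCOC)c(CC=C(C)C)c(OCOC)c1C[C@H](O[Si](C)(C)C(C)(C)C)C(C)C | intermediate
19 | 3-[(2S)-2-{[tert-butyl(dimethyl)silyl]oxy}-3-methylbutyl]-6-hydroxy-2-methoxy-4-(methoxymethoxy)-5-(3-methylbut-2-en-1-yl)benzaldehyde | COc1c(C=O)c(O)c(CC=C(C)C)c(OCOC)c1C[C@H](O[Si](C)(C)C(C)(C)C)C(C)C | intermediate
20 | 3-[(2S)-2-{[tert-butyl(dimethyl)silyl]oxy}-3-methylbutyl]-2-methoxy-4-(methoxymethoxy)-6-{2-[4-(methoxymethoxy)phenyl]-2-oxoethoxy}-5-(3-methylbut-2-en-1-yl)benzaldehyde | COc1c(C=O)c(OCC(=O)c2ccc(OCOC)cc2)c(CC=C(C)C)c(OCOC)c1C[C@H](O[Si](C)(C)C(C)(C)C)C(C)C | intermediate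
21 | 6-[(2S)-2-{[tert-butyl(dimethyl)silyl]oxy}-3-methylbutyl]-3-hydroxy-5-methoxy-7-(methoxymethoxy)-3-[4-(methoxymethoxy)phenyl]-8-(3-methylbut-2-en-1-yl)-2,3-dihydro-4H-chromen-4-one (both C3 epimers) | COc1c(C[C@H](O[Si](C)(C)C(C)(C)C)C(C)C)c(OCOC)c(CC=C(C)C)c2OCC(O)(c3ccc(OCOC)cc3)C(=O)c12 | intermediate
22 | chlorosulfite ester of 21 at the C3 oxygen (not isolated) | COc1c(C[C@H](O[Si](C)(C)C(C)(C)C)C(C)C)c(OCOC)c(CC=C(C)C)c2OCC(OS(Cl)=O)(c3ccc(OCOC)cc3)C(=O)c12 | intermediate
23 | 6-[(2S)-2-{[tert-butyl(dimethyl)silyl]oxy}-3-methylbutyl]-5-methoxy-7-(methoxymethoxy)-3-[4-(methoxymethoxy)phenyl]-8-(3-methylbut-2-en-1-yl)-4H-chromen-4-one | COc1c(C[C@H](O[Si](C)(C)C(C)(C)C)C(C)C)c(OCOC)c(CC=C(C)C)c2occ(-c3ccc(OCOC)cc3)c(=O)c12 | intermediate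
24 | 7-hydroxy-6-[(2S)-2-hydroxy-3-methylbutyl]-3-(4-hydroxyphenyl)-5-methoxy-8-(3-methylbut-2-en-1-yl)-4H-chromen-4-one | COc1c(C[C@H](O)C(C)C)c(O)c(CC=C(C)C)c2occ(-c3ccc(O)cc3)c(=O)c12 | target

## Step count and least certain steps

Total: 15 steps. Longest linear sequence: 11 steps (steps 1–3 and 8–15, from L-valine); the line from 5-methoxyresorcinol is 10 steps (steps 6–15).

**Step 13 (key step).** The most likely failure is slow or reversible addition of the carbene to an aldehyde flanked by two ortho oxygen substituents, so that the Breslow intermediate does not build up. Base-induced enolisation of the aryloxymethyl ketone with aldol closure onto the aldehyde and loss of water would then take over.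
Fallback: the C3–C4 bond is made with normal polarity. Salicylaldehyde 19 is treated with excess 4-(MeOCH2O)C6H4CH2MgCl in THF at 0 °C to give the secondary benzylic alcohol F1. Oxidation with MnO2 in CH2Cl2 gives the 2′-hydroxydeoxybenzoin F2. Heating F2 with N,N-dimethylformamide dimethyl acetal in toluene inserts C2 and closes ring C, returning to the route at isoflavone 23 and bypassing steps 12–14.

**Step 11.** The risk is loss of selectivity among the acid-labile groups: partial cleavage of the second aryl MOM ether or of the silyl ether, or incomplete conversion when the Lewis acid is tied up by the product phenoxide.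
Fallback: both aryl MOM ethers of 18 are removed under nearly neutral conditions (Me3SiOTf and 2,2′-bipyridyl in CH2Cl2 at 0 °C, then water) to give the dihydroxy aldehyde F3. The non-chelated hydroxyl para to the aldehyde is then re-protected selectively (MOMCl, K2CO3, acetone, 0 °C); the ortho hydroxyl is held back by its hydrogen bond to the carbonyl. This returns to 19.

**Step 14.** The risk is that the chlorosulfite ionises or is displaced instead of eliminating. Substitution by chloride or an α-ketol rearrangement (shift of the aryl group from C3 to C4) would compete with formation of the C2=C3 bond.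
Fallback: the hydroxyl is removed reductively. Ketol 21 is treated with SmI2 in THF–MeOH at −78 °C (reductive cleavage of an α-hydroxy ketone) to give the isoflavanone F4. Dehydrogenation with DDQ in 1,4-dioxane at 80 °C returns to 23.

**Step 15.** The risk is acid-induced closure of the prenyl group onto the freed C7 hydroxyl (chroman formation), or hydration of the alkene, before the last protecting group has gone.
Fallback: deprotection in two non-protic stages. The aryl MOM ethers of 23 are exchanged with Me3SiOTf and 2,2′-bipyridyl in CH2Cl2 at 0 °C and hydrolysed with water to give the bis-phenol silyl ether F5. HF·pyridine in THF–pyridine at 0 °C then removes the silyl group and gives 24.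

**Step 12.** The risk is slow alkylation of the hindered, hydrogen-bonded phenoxide, followed by enolisation of the product and aldol cyclodehydration to a benzofuran on longer exposure to carbonate.
Fallback: etherification without base. Bromide 8 is converted with HCO2Na in aqueous ethanol at reflux into the hydroxy ketone F6. F6 is coupled with phenol 19 under Mitsunobu conditions (PPh3, diisopropyl azodicarboxylate, THF, 0 °C → rt), returning to 20.

## Further compounds

F1 | step 13 | 1-{3-[(2S)-2-{[tert-butyl(dimethyl)silyl]oxy}-3-methylbutyl]-6-hydroxy-2-methoxy-4-(methoxymethoxy)-5-(3-methylbut-2-en-1-yl)phenyl}-2-[4-(methoxymethoxy)phenyl]ethan-1-ol (both carbinol epimers) | COc1c(C(O)Cc2ccc(OCOC)cc2)c(O)c(CC=C(C)C)c(OCOC)c1C[C@H](O[Si](C)(C)C(C)(C)C)C(C)C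
F2 | step 13 | 1-{3-[(2S)-2-{[tert-butyl(dimethyl)silyl]oxy}-3-methylbutyl]-6-hydroxy-2-methoxy-4-(methoxymethoxy)-5-(3-methylbut-2-en-1-yl)phenyl}-2-[4-(methoxymethoxy)phenyl]ethan-1-one | COc1c(C(=O)Cc2ccc(OCOC)cc2)c(O)c(CC=C(C)C)c(OCOC)c1C[C@H](O[Si](C)(C)C(C)(C)C)C(C)C
F3 | step 11 | 3-[(2S)-2-{[tert-butyl(dimethyl)silyl]oxy}-3-methylbutyl]-4,6-dihydroxy-2-methoxy-5-(3-methylbut-2-en-1-yl)benzaldehyde | COc1c(C=O)c(O)c(CC=C(C)C)c(O)c1C[C@H](O[Si](C)(C)C(C)(C)C)C(C)C
F4 | step 14 | 6-[(2S)-2-{[tert-butyl(dimethyl)silyl]oxy}-3-methylbutyl]-5-methoxy-7-(methoxymethoxy)-3-[4-(methoxymethoxy)phenyl]-8-(3-methylbut-2-en-1-yl)-2,3-dihydro-4H-chromen-4-one (both C3 epimers) | COc1c(C[C@H](O[Si](C)(C)C(C)(C)C)C(C)C)c(OCOC)c(CC=C(C)C)c2OCC(c3ccc(OCOC)cc3)C(=O)c12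
F5 | step 15 | 6-[(2S)-2-{[tert-butyl(dimethyl)silyl]oxy}-3-methylbutyl]-7-hydroxy-3-(4-hydroxyphenyl)-5-methoxy-8-(3-methylbut-2-en-1-yl)-4H-chromen-4-one | COc1c(C[C@H](O[Si](C)(C)C(C)(C)C)C(C)C)c(O)c(CC=C(C)C)c2occ(-c3ccc(O)cc3)c(=O)c12
F6 | step 12 | 2-hydroxy-1-[4-(methoxymethoxy)phenyl]ethan-1-one | OCC(=O)c1ccc(OCOC)cc1
A1 | alternative 1 | 5-methoxy-2-(3-methylbut-2-en-1-yl)-3-(triisopropylsilyloxy)-4-[(2S)-2-(tert-butyldimethylsilyloxy)-3-methylbutyl]phenol | COc1cc(O)c(CC=C(C)C)c(O[Si](C(C)C)(C(C)C)C(C)C)c1C[C@H](O[Si](C)(C)C(C)(C)C)C(C)C
A2 | alternative 1 | 2-[(2S)-2-(tert-butyldimethylsilyloxy)-3-methylbutyl]-3-methoxycyclobut-2-en-1-one | COC1=C(C[C@H](O[Si](C)(C)C(C)(C)C)C(C)C)C(=O)C1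
A3 | alternative 1 | triisopropyl[(5-methylhex-4-en-1-yn-1-yl)oxy]silane | CC(C)=CCC#CO[Si](C(C)C)(C(C)C)C(C)C
A4 | alternative 2 | 1-{6-hydroxy-2-methoxy-4-(methoxymethoxy)-3-[(2S)-2-(methoxymethoxy)-3-methylbutyl]-5-(3-methylbut-2-en-1-yl)phenyl}-2-[4-(methoxymethoxy)phenyl]ethan-1-one | COc1c(C(=O)Cc2ccc(OCOC)cc2)c(O)c(CC=C(C)C)c(OCOC)c1C[C@H](OCOC)C(C)C
A5 | alternative 2 | 3-methoxy-5-(methoxymethoxy)-4-[(2S)-2-(methoxymethoxy)-3-methylbutyl]-6-(3-methylbut-2-en-1-yl)-2-(trimethylsilyl)phenyl trifluoromethanesulfonate | COc1c([Si](C)(C)C)c(OS(=O)(=O)C(F)(F)F)c(CC=C(C)C)c(OCOC)c1C[C@H](OCOC)C(C)C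
A6 | alternative 2 | [4-(methoxymethoxy)phenyl]acetic acid | COCOc1ccc(CC(=O)O)cc1
A7 | alternative 3 | 5-methoxy-7-(methoxymethoxy)-6-[(2S)-2-(methoxymethoxy)-3-methylbutyl]-3-[4-(methoxymethoxy)phenyl]-8-(3-methylbut-2-en-1-yl)-4H-chromen-4-one | COc1c(C[C@H](OCOC)C(C)C)c(OCOC)c(CC=C(C)C)c2occ(-c3ccc(OCOC)cc3)c(=O)c12
A8 | alternative 3 | (2Z)-3-{5-methoxy-3-(methoxymethoxy)-4-[(2S)-2-(methoxymethoxy)-3-methylbutyl]-2-(3-methylbut-2-en-1-yl)phenoxy}-2-[4-(methoxymethoxy)phenyl]prop-2-enoic acid | COc1cc(O/C=C(/c2ccc(OCOC)cc2)C(=O)O)c(CC=C(C)C)c(OCOC)c1C[C@H](OCOC)C(C)C
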